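## Retrosynthetic overview
1. The oxane is (2R,4R,6S): the C4 aryl and C6 chain are cis and the C2 aryl is trans to both (axial). This is the less stable C2 epimer of the all-equatorial ring. Closing the ring from a C3 carbinol would give the all-cis isomer under kinetic and thermodynamic control, so that closure is not used.
2. The last bond made is C6–H. It comes from invertive hydride opening of the C–OAr bond of a benzo-fused 2,8-dioxabicyclo[3.3.1]nonane ketal.
3. The oxane ring is closed at O–C2 by capture of the diarylheptanoid p-quinone methide with the C3 hemiketal oxygen. The bridge holds the chalcone aryl axial, so the C2 aryl settles exo, which is trans.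
4. The C–C union is an enantioselective conjugate Friedel–Crafts addition of helichrysetin to C5 of the natural 4,6-dien-3-one. Ring order: chroman hemiketal ring, then oxane ring, then the chroman ring is reopened.
5. Each partner comes from one aldol condensation of two commercial compounds.

Numbering: heptanoid C1–C7 runs from the arylethyl end (C3 = oxane C6, C5 = oxane C4, C7 = oxane C2). Primed numbers refer to chalcone ring A.

Assumption: the quinidine-derived primary amine is taken to give the (5R) adduct. If it gives the antipode, its quinine-derived pseudoenantiomer is used and nothing else changes.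

## Route

Step 1
Reactants: 1 2',4'-dihydroxy-6'-methoxyacetophenone; 2 4-hydroxybenzaldehyde
Product: 3 helichrysetin, that is (E)-1-(2,4-dihydroxy-6-methoxyphenyl)-3-(4-hydroxyphenyl)prop-2-en-1-one
Conditions: KOH (50% aq, 12 equiv), EtOH, 0 °C → rt, 48 h; then cold 2 M HCl to pH 4
Reagents that add atoms: none
Why: Claisen–Schmidt aldol condensation, in which the methyl ketone enolate of 1 adds to 2, E1cB loss of water gives only the conjugated E enone, strong base holds it as the open chalcone phenolate, and cold acidification releases it.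

Step 2
Reactants: 4 4-(4-hydroxyphenyl)butan-2-one (raspberry ketone); 5 (E)-4-hydroxycinnamaldehyde
Product: 6 (4E,6E)-1,7-bis(4-hydroxyphenyl)hepta-4,6-dien-3-one
Conditions: pyrrolidine (30 mol%), AcOH (30 mol%), THF, rt → 40 °C, 24 h
Reagents that add atoms: none
Why: Amine-catalysed crossed aldol condensation, in which pyrrolidine forms the less substituted enamine of methyl ketone 4, this attacks the iminium ion of 5 through the methyl carbon only, and elimination gives the fully conjugated E,E dienone with the phenols left free.

Step 3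
Reactants: 3 helichrysetin (1.2 equiv); 6 dienone
Product: 9 bridged aryl alkyl ketal (heptanoid 3S,5S,7R; O4' on C3; O3 on C7; C7 aryl exo), via Michael adduct 7 (not isolated), via quinone methide hemiketal 8 (not isolated)
Conditions: (9R)-6'-methoxycinchonan-9-amine (9-amino-9-deoxy-epi-quinidine, 20 mol%), CF3CO2H (40 mol%), THF, 35 °C, 72 h; evaporate; TsOH·H2O (30 mol%), (CF3)2CHOH–CH2Cl2 1:4 (0.02 M), 0 °C → rt
Reagents that add atoms: none
Why: Proposed new method: the primary amine forms the dienone iminium ion while its protonated quinuclidine binds the acidic 4'-phenolate of 3, so C3' (the only ring carbon flanked by two enolisable OH groups, hence 1,3-dicarbonyl-like) adds 1,4 to one face of C5 and sets it as R (closest known type: cinchona primary amine catalysed Michael addition of 4-hydroxycoumarin, naphthols and similar vinylogous acids to enones, which stays 1,4-selective on δ-aryl dienones because the styrene remains conjugated); 7 rests as its 4'-O hemiketal with the 2'-OH tied up by chelation to the ketone, and its axial anomeric OH and peri-strained pseudoaxial styryl arm lie on the same face, so acid protonation of the p-hydroxystyrene at C6 gives 8, whose C7 is captured 6-exo by the hemiketal oxygen (closest known types: acid-induced p-quinone methide oxa-cyclisation to 2-aryloxanes, and Michael/ketalisation cascades to 2,8-dioxabicyclo[3.3.1]nonanes); the bridge fixes C3, and reversible closure fixes C7, because the endo site over the arene is blocked and the aryl ends exo (equatorial), trans to the axial chalcone aryl.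

Step 4
Reactants: 9 bridged aryl alkyl ketal
Product: 12 (E)-1-{2,4-dihydroxy-3-[(2R,4R,6S)-2-(4-hydroxyphenyl)-6-[2-(4-hydroxyphenyl)ethyl]oxan-4-yl]-6-methoxyphenyl}-3-(4-hydroxyphenyl)prop-2-en-1-one, via oxocarbenium aryloxytrifluoroborate zwitterion 10 (not isolated), via difluoroboryl ether 11 (not isolated)
Conditions: Et3SiH (5 equiv), BF3·OEt2 (3 equiv), CH2Cl2–MeCN 1:1, −40 °C, 1 h; sat. aq NaHCO3 added at −40 °C; chromatography on Et3N-washed silica
Reagents that add atoms: none
Why: Kishi-type ionic reduction of a ketal, in which BF3 ionises only the C3–OAr bond to give 10 (the acylphenoxide is the best leaving group, and ketal ionisation is orders of magnitude faster than ionisation of the C7 benzylic ether at −40 °C), and Et3SiH then attacks the face opposite the departing bulky chalcone aryl (invertive opening, as known for bridged bicyclic ketals with Et3SiH and a Lewis acid), placing H trans and the arylethyl chain cis to the C5 aryl, so that C3 is set as S while C5 and C7 are untouched and the cold basic quench prevents C7 epimerisation.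

## Compound list
1 | 2',4'-dihydroxy-6'-methoxyacetophenone | COc1cc(O)cc(O)c1C(C)=O | starting material
2 | 4-hydroxybenzaldehyde | O=Cc1ccc(O)cc1 | starting material
3 | helichrysetin | COc1cc(O)cc(O)c1C(=O)/C=C/c1ccc(O)cc1 | intermediate
4 | 4-(4-hydroxyphenyl)butan-2-one | CC(=O)CCc1ccc(O)cc1 | starting material
5 | (E)-4-hydroxycinnamaldehyde | O=C/C=C/c1ccc(O)cc1 | starting material
6 | (4E,6E)-1,7-bis(4-hydroxyphenyl)hepta-4,6-dien-3-one | O=C(CCc1ccc(O)cc1)/C=C/C=C/c1ccc(O)cc1 | intermediate
7 | (5R,6E)-5-{2,6-dihydroxy-3-[(E)-3-(4-hydroxyphenyl)acryloyl]-4-methoxyphenyl}-1,7-bis(4-hydroxyphenyl)hept-6-en-3-one (Michael adduct, keto form) | O=C(CCc1ccc(O)cc1)C[C@H](/C=C/c1ccc(O)cc1)c1c(O)cc(OC)c(C(=O)/C=C/c2ccc(O)cc2)c1O | intermediate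
8 | (3S,5S) 4'-O chroman hemiketal of 7 with the C6–C7 styrene protonated to the p-quinone methide | COc1cc2O[C@@](O)(CCc3ccc(O)cc3)C[C@H](CC=C3C=CC(=O)C=C3)c2c(O)c1C(=O)/C=C/c1ccc(O)cc1 | intermediate
9 | benzo-fused 2,8-dioxabicyclo[3.3.1]nonane ketal (heptanoid 3S,5S,7R; C3 bears O4', O3 and the arylethyl chain; C7 aryl exo; 2'-OH free) | COc1cc2O[C@@]3(CCc4ccc(O)cc4)C[C@H](C[C@H](c4ccc(O)cc4)O3)c2c(O)c1C(=O)/C=C/c1ccc(O)cc1 | intermediate
10 | (5S,7R) cyclic C3 oxocarbenium ion with 4'-O-trifluoroborate (zwitterion) | COc1cc(O[B-](F)(F)F)c([C@@H]2CC(CCc3ccc(O)cc3)=[O+][C@@H](c3ccc(O)cc3)C2)c(O)c1C(=O)/C=C/c1ccc(O)cc1 | intermediate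
11 | 4'-O-difluoroboryl ether of 12 (oxane 2R,4R,6S) | COc1cc(OB(F)F)c([C@@H]2C[C@H](CCc3ccc(O)cc3)O[C@@H](c3ccc(O)cc3)C2)c(O)c1C(=O)/C=C/c1ccc(O)cc1 | intermediate
12 | CNP0215517.2, oxane (2R,4R,6S) | COc1cc(O)c([C@@H]2C[C@H](CCc3ccc(O)cc3)O[C@@H](c3ccc(O)cc3)C2)c(O)c1C(=O)/C=C/c1ccc(O)cc1 | target

## Count and risks
Total steps: 4. Longest linear sequence: 3 (step 1 or step 2, then steps 3 and 4).

**Step 3 (most likely to fail).**
- The deactivated push–pull dienone and the bulky, acyl-deactivated nucleophile may react slowly.
- The nucleophile may react at C5' instead of C3'.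
- The amine may isomerise the chalcone to the flavanone.
- In the acid stage, 8 may leak to a 2-arylchroman through the 4'-OH.

The fallback sets out from 1 and 6 and comes back at 9. It leaves the chalcone arm off until the rings are made. Acetophenone 1 is more nucleophilic than 3 and has no enone or flavanone channel. It is added to 6 under the same iminium catalysis to give the acetyl Michael adduct F1. TsOH in (CF3)2CHOH takes this through the acetyl quinone methide hemiketal F2 to the acetyl bridged ketal F3, which can be recrystallised to raise the ee. Claisen–Schmidt condensation of F3 with 2 (KOH, EtOH, rt) then gives 9, since the ketal and the benzylic ether are stable to base.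

**Step 4.**
- Hydride may enter syn to the chalcone aryl and give the C3 epimer.
- The C7–O bond may ionise, giving the all-cis epimer or the C7-deoxygenated chain.

The fallback sets out from 9 and comes back at 12. It gives up the protecting-group-free endgame. Ac2O, pyridine and DMAP give the tetraacetate ketal F4. Its electron-poor aryl groups close every quinone methide channel, and it dissolves in pure CH2Cl2. Et3SiH with TiCl4 at −78 °C then opens the ketal through a tight ion pair with inversion, giving the tetraacetate oxane F5 (4'-OH free). K2CO3 in MeOH at 0 °C removes the acetates to give 12.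

**Step 1.**
- The tris-phenolate deactivates both partners.
- The product may close to the flavanone on work-up.

The fallback sets out from 1 and 2 and comes back at 3. MOMCl and iPr2NEt convert 1 into the 4'-MOM acetophenone F6 (the chelated 2'-OH stays free) and 2 into 4-(methoxymethoxy)benzaldehyde F7. KOH in EtOH condenses them to bis-MOM helichrysetin F8. HCl in MeOH at 40 °C releases 3.

## Further compounds
F1 | step 3 | (5R,6E)-5-(3-acetyl-2,6-dihydroxy-4-methoxyphenyl)-1,7-bis(4-hydroxyphenyl)hept-6-en-3-one | O=C(CCc1ccc(O)cc1)C[C@H](/C=C/c1ccc(O)cc1)c1c(O)cc(OC)c(C(C)=O)c1O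
F2 | step 3 | (3S,5S) acetyl quinone methide hemiketal | COc1cc2O[C@@](O)(CCc3ccc(O)cc3)C[C@H](CC=C3C=CC(=O)C=C3)c2c(O)c1C(C)=O
F3 | step 3 | (3S,5S,7R) acetyl bridged ketal | COc1cc2O[C@@]3(CCc4ccc(O)cc4)C[C@H](C[C@H](c4ccc(O)cc4)O3)c2c(O)c1C(C)=O
F4 | step 4 | tetraacetate of ketal 9 (3S,5S,7R) | COc1cc2O[C@@]3(CCc4ccc(OC(C)=O)cc4)C[C@H](C[C@H](c4ccc(OC(C)=O)cc4)O3)c2c(OC(C)=O)c1C(=O)/C=C/c1ccc(OC(C)=O)cc1
F5 | step 4 | tetraacetate of 12 with free 4'-OH, oxane (2R,4R,6S) | COc1cc(O)c([C@@H]2C[C@H](CCc3ccc(OC(C)=O)cc3)O[C@@H](c3ccc(OC(C)=O)cc3)C2)c(OC(C)=O)c1C(=O)/C=C/c1ccc(OC(C)=O)cc1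
F6 | step 1 | 2'-hydroxy-6'-methoxy-4'-(methoxymethoxy)acetophenone | COCOc1cc(O)c(C(C)=O)c(OC)c1
F7 | step 1 | 4-(methoxymethoxy)benzaldehyde | COCOc1ccc(C=O)cc1
F8 | step 1 | 4,4'-bis-O-methoxymethyl helichrysetin | COCOc1ccc(/C=C/C(=O)c2c(O)cc(OCOC)cc2OC)cc1
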